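The earlier runs and the new flask stem from a simulated flask for an exercise.

Count time constants, the time in which the starting material falls by a factor of e.

the same everywhere: starting material 1.1 M; gas 200 mM (held)

|  | initiator | temperature | remark | time |
|---|---|---|---|---|
| alpha | 72 mM | 90 °C | run made earlier |  |
| ash | 36 mM | 60 °C |  | 10 d |
| cedar | 36 mM | 90 °C |  | 5.0 d |

alpha run (percent of the starting material charged)

| time / h | product / % | starting material / % |
|---|---|---|
| 1.00 | 8.0 | 93.4 |
| 2.00 | 12.8 | 87.1 |
| 3.00 | 18.8 | 80.5 |
| 6.00 | 34.2 | 64.8 |
| 12.0 | 57.0 | 42.5 |

(each reading ± 0.5 percentage points)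

- at the start none of the gas is in solution
- the earlier runs do not show what temperature does; that part of a forecast is a guess
- no earlier run changes the charge of initiator; that part of a forecast is a guess

- which one finishes higher in amount of product, in percent of the starting material charged ("neither" within 2 percentage points) (ash / cedar / neither)
- amount of product at the end, in percent of the starting material charged, ash
- amount of product at the end, in percent of the starting material charged, cedar

The last alpha reading leaves 42.5% of the starting material after 12.0 h, so its time constant is 14.0 h. The product gives a second way, from separate readings: 57.0% formed in the same time gives 14.2 h. The two agree within the scatter, so I trust the figure. The reading at 3.00 h gives 13.8 h, so the decay looks exponential, or pseudo-first-order.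

No earlier run changes the initiator, so the next step is my guess: if chains start from initiator and end in pairs, the rate goes as the square root of [initiator]. Cedar's charge then stretches the time constant to 19.8 h. Its 5.0 d holds 6.05 such time constants, which leaves 0.236% of the starting material and makes 99.8% product, if the initiator holds up. Ash's 10 d counts 12.1 of them at the same rate, but ash stands at 60 °C, and what cooling does is a guess too.

The forecast says cedar ends higher, with 60% for ash and 96% for cedar. It lets the initiator fade, so its cedar figure is lower than mine, and of its ash figure it says “The uncertainty is wide”.

The flasks give 50.6% for ash and 99.6% for cedar, so cedar ends higher.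

    initiator → 2 initiating radical (k = 0.0120 h⁻¹, Ea = 120 kJ mol⁻¹)
    starting material + initiating radical → capped initiator + first chain carrier (k = 2.10 × 10⁷ M⁻¹ h⁻¹, Ea = 17.0 kJ mol⁻¹)
    reagent + first chain carrier ⇌ product + second chain carrier (K = 2.60, k = 2.00 × 10⁷ M⁻¹ h⁻¹, Ea = 33.0 kJ mol⁻¹, ΔH = −54.0 kJ mol⁻¹)
    starting material + second chain carrier → by-product + first chain carrier (k = 9.20 × 10⁵ M⁻¹ h⁻¹, Ea = 46.0 kJ mol⁻¹)
    2 second chain carrier → ended chains (k = 4.00 × 10⁷ M⁻¹ s⁻¹, Ea = 22.0 kJ mol⁻¹)
    gas ⇌ reagent, rate k6*(csat - [reagent]) (kL = 4.60 h⁻¹)
    (constants at 90 °C)

Cedar's 0.42% of starting material left makes its time constant, averaged over the run, 21.9 h, against the 19.8 h I reckoned from 14.0 h. Ash ends lower because of its lower temperature: at 90 °C it reaches 100%, while its 49% left gives an average time constant of 341 h. Stretching that by the same square root, the neighbour of ash with 0.014 M of initiator should keep 64.4% of its starting material, and it keeps 65%.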